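**Retrosynthetic overview**
- The target comes from chroman 21 by cleavage of two MOM ethers, galloylation of O5 and O4' and hydrogenolysis of nine benzyl ethers; the MOM groups mark exactly the two phenols to be acylated.
- Key disconnection: the aryl ether bond O1–C8a of ring C. C8a of ring A enters as the only halogen-bearing carbon, so it cannot be confused with the oxygen-bearing C5 and C7, and ring C closes by C–O coupling in which the C2–O bond is never broken. This leads back to the anti bromo alcohol 20.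
- 20 comes from ketone 19 by chelation-controlled reduction (sets C2); 19 comes from Weinreb amide 14 and the ring B Grignard reagent 18.
- 14 comes from an Evans glycolate alkylation (sets C3) of imide 11 with the ring A benzylic bromide 7. Bromide 7 is made from 5-bromoresorcinol by formylation next to bromine; the formyl group then tells O5 (ortho, hydrogen-bonded) from O7 (para).
- Rings A and B are bought; ring C is the only ring formed (step 13).

Key step: step 13

Remark on the chemistry: (R)-4-benzyloxazolidin-2-one, benzyloxyacetyl chloride, 2-(benzyloxy)phenol and 3,4,5-tris(benzyloxy)benzoic acid are taken as purchasable. Ring A is brought in as a benzylic electrophile whose substitution pattern is fixed by formylation, because an ortho-metalated 1-bromo-3,5-dialkoxybenzene would have three competing deprotonation sites and would tend to lose metal bromide to an aryne.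

**Route**

Step 1
Reactants: 1 5-bromoresorcinol
Product: 3 2-bromo-4,6-dihydroxybenzaldehyde, via aryl iminium chloride 2 (not isolated)
Conditions: POCl3, DMF, MeCN, 0 °C to rt; then H2O, 50 °C
Reagents that add atoms: N,N-dimethylformamide CN(C)C=O; water O
Why: Vilsmeier–Haack formylation should occur para to one hydroxyl and ortho to the other, as with resorcinol and orcinol, which puts the formyl carbon (future C4) next to the bromine-bearing carbon (future C8a).

Step 2
Reactants: 3 2-bromo-4,6-dihydroxybenzaldehyde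
Product: 4 4-(benzyloxy)-2-bromo-6-hydroxybenzaldehyde
Conditions: BnBr (1.05 equiv), KHCO3, MeCN, 60 °C
Reagents that add atoms: benzyl bromide BrCc1ccccc1
Why: Williamson etherification with a weak base should alkylate only the more acidic para hydroxyl (future O7), because the ortho hydroxyl is held in a hydrogen bond to the formyl group.

Step 3
Reactants: 4 4-(benzyloxy)-2-bromo-6-hydroxybenzaldehyde
Product: 5 4-(benzyloxy)-2-bromo-6-(methoxymethoxy)benzaldehyde
Conditions: MOMCl, i-Pr2NEt, CH2Cl2, 0 to 40 °C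
Reagents that add atoms: chloromethyl methyl ether COCCl
Why: O-alkylation of the remaining chelated phenol (future O5) with the reactive α-chloro ether gives the MOM acetal, orthogonal to the benzyl ethers.

Step 4
Reactants: 5 4-(benzyloxy)-2-bromo-6-(methoxymethoxy)benzaldehyde
Product: 6 [4-(benzyloxy)-2-bromo-6-(methoxymethoxy)phenyl]methanol
Conditions: NaBH4, THF/MeOH, 0 °C
Reagents that add atoms: none
Why: Borohydride reduction of the aldehyde leaves the aryl bromide and both ethers untouched.

Step 5
Reactants: 6 [4-(benzyloxy)-2-bromo-6-(methoxymethoxy)phenyl]methanol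
Product: 7 5-(benzyloxy)-1-bromo-2-(bromomethyl)-3-(methoxymethoxy)benzene
Conditions: CBr4, PPh3, CH2Cl2, 0 °C; short alumina plug, high vacuum, used at once
Reagents that add atoms: carbon tetrabromide BrC(Br)(Br)Br
Why: The Appel reaction converts the benzylic alcohol to the bromide under neutral conditions that spare the MOM acetal; the electron-rich bromide is not stored.

Step 6
Reactants: 8 (R)-4-benzyloxazolidin-2-one; 9 benzyloxyacetyl chloride
Product: 11 (4R)-4-benzyl-3-[2-(benzyloxy)acetyl]-1,3-oxazolidin-2-one, via lithium oxazolidinide 10 (not isolated)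
Conditions: n-BuLi, THF, −78 °C; then 9, −78 to 0 °C
Reagents that add atoms: none
Why: N-acylation of the lithiated oxazolidinone with the acid chloride is the standard entry to Evans glycolate imides.

Step 7
Reactants: 11 (4R)-4-benzyl-3-[2-(benzyloxy)acetyl]-1,3-oxazolidin-2-one; 7 5-(benzyloxy)-1-bromo-2-(bromomethyl)-3-(methoxymethoxy)benzene
Product: 13 (4R)-4-benzyl-3-[(2S)-2-(benzyloxy)-3-[4-(benzyloxy)-2-bromo-6-(methoxymethoxy)phenyl]propanoyl]-1,3-oxazolidin-2-one, via sodium Z-enolate 12 (not isolated)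
Conditions: NaN(SiMe3)2, THF, −78 °C; then 7 (limiting), −78 to −40 °C
Reagents that add atoms: none
Why: Evans glycolate alkylation: the chelated Z-enolate is shielded on one face by the C4 benzyl group of the R auxiliary, so the benzylic bromide should enter from the other face and set the 2S centre (future C3).

Step 8
Reactants: 13 (4R)-4-benzyl-3-[(2S)-2-(benzyloxy)-3-[4-(benzyloxy)-2-bromo-6-(methoxymethoxy)phenyl]propanoyl]-1,3-oxazolidin-2-one
Product: 14 (2S)-2-(benzyloxy)-3-[4-(benzyloxy)-2-bromo-6-(methoxymethoxy)phenyl]-N-methoxy-N-methylpropanamide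
Conditions: MeNH(OMe)·HCl, AlMe3, CH2Cl2, 0 °C to rt; aq. KNaC4H4O6 work-up
Reagents that add atoms: N,O-dimethylhydroxylamine hydrochloride CNOC.Cl
Why: Weinreb transamidation with the aluminium amide should attack the exocyclic carbonyl, activated by the α-alkoxy group, and release the auxiliary without touching the α-centre.

Step 9
Reactants: 15 2-(benzyloxy)phenol
Product: 16 2-(benzyloxy)-4-bromophenol
Conditions: NBS, MeCN, 0 °C
Reagents that add atoms: N-bromosuccinimide O=C1CCC(=O)N1Br
Why: Electrophilic aromatic bromination is directed para to the free hydroxyl, the stronger donor, as with guaiacol.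

Step 10
Reactants: 16 2-(benzyloxy)-4-bromophenol
Product: 17 2-(benzyloxy)-4-bromo-1-(methoxymethoxy)benzene
Conditions: MOMCl, i-Pr2NEt, CH2Cl2, 0 °C to rt
Reagents that add atoms: chloromethyl methyl ether COCCl
Why: MOM acetal formation on the phenol marks the future O4' for later acylation.

Step 11
Reactants: 17 2-(benzyloxy)-4-bromo-1-(methoxymethoxy)benzene; 14 (2S)-2-(benzyloxy)-3-[4-(benzyloxy)-2-bromo-6-(methoxymethoxy)phenyl]-N-methoxy-N-methylpropanamide
Product: 19 (2S)-2-(benzyloxy)-3-[4-(benzyloxy)-2-bromo-6-(methoxymethoxy)phenyl]-1-[3-(benzyloxy)-4-(methoxymethoxy)phenyl]propan-1-one, via aryl Grignard reagent 18 (not isolated)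
Conditions: Mg turnings, I2 (cat.), THF, 50 °C; then 14, THF, 0 °C; aq. NH4Cl
Reagents that add atoms: none
Why: Grignard addition to the Weinreb amide stops at the magnesium chelate, so the ketone forms only on quench, without over-addition or α-epimerisation, and the aryl bromide of ring A does not exchange with an aryl Grignard reagent.

Step 12
Reactants: 19 (2S)-2-(benzyloxy)-3-[4-(benzyloxy)-2-bromo-6-(methoxymethoxy)phenyl]-1-[3-(benzyloxy)-4-(methoxymethoxy)phenyl]propan-1-one
Product: 20 (1R,2S)-2-(benzyloxy)-3-[4-(benzyloxy)-2-bromo-6-(methoxymethoxy)phenyl]-1-[3-(benzyloxy)-4-(methoxymethoxy)phenyl]propan-1-ol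
Conditions: Zn(BH4)2, Et2O/CH2Cl2, −30 to 0 °C; then H2O
Reagents that add atoms: none
Why: Chelation-controlled (Cram chelate) reduction: divalent zinc bridges the carbonyl and the α-benzyloxy oxygen and hydride enters from the face of the small α-hydrogen, which should set C1 as R, anti to the 2S ether.

Step 13
Reactants: 20 (1R,2S)-2-(benzyloxy)-3-[4-(benzyloxy)-2-bromo-6-(methoxymethoxy)phenyl]-1-[3-(benzyloxy)-4-(methoxymethoxy)phenyl]propan-1-ol
Product: 21 (2R,3S)-3,7-bis(benzyloxy)-2-[3-(benzyloxy)-4-(methoxymethoxy)phenyl]-5-(methoxymethoxy)chroman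
Conditions: CuI (10 mol %), 3,4,7,8-tetramethyl-1,10-phenanthroline (20 mol %), Cs2CO3, toluene (0.02 M), 110 °C
Reagents that add atoms: none
Why: Intramolecular Ullmann-type etherification: Cs2CO3 puts the C1 alkoxide on monovalent copper, the ortho C–Br bond adds oxidatively to give a seven-membered aryl alkoxide of trivalent copper, and C–O reductive elimination forms O1–C8a and returns monovalent copper. The closest known reaction type is the copper- or palladium-catalysed cyclisation of 3-(2-bromoaryl)propanols with a secondary carbinol to 2-substituted chromans. Ring C closes as a six-membered ring by exo attack of the tethered oxygen on C8a, the only ring A carbon that carries a halogen. No stereocentre is made; the C–O bonds at C2 and C3 are never broken, so the 1R,2S anti pattern should become 2R,3S unchanged. The step needs C–O reductive elimination to outrun β-hydride loss from the benzylic alkoxide and intermolecular coupling; copper with a phenanthroline ligand has little tendency to β-hydride elimination, high dilution favours the ring, and the benzyl ether on O3 removes the five-membered alternative.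

Step 14
Reactants: 21 (2R,3S)-3,7-bis(benzyloxy)-2-[3-(benzyloxy)-4-(methoxymethoxy)phenyl]-5-(methoxymethoxy)chroman
Product: 22 (2R,3S)-3,7-bis(benzyloxy)-2-[3-(benzyloxy)-4-hydroxyphenyl]chroman-5-ol
Conditions: 2 M HCl, MeOH/THF, 45 °C
Reagents that add atoms: none
Why: Acid-catalysed acetal methanolysis should cleave both aryl MOM ethers, with methanol trapping the methoxymethyl cation as dimethoxymethane, and leave the benzyl ethers and the chroman intact.

Step 15
Reactants: 22 (2R,3S)-3,7-bis(benzyloxy)-2-[3-(benzyloxy)-4-hydroxyphenyl]chroman-5-ol; 23 3,4,5-tris(benzyloxy)benzoic acid (2.4 equiv)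
Product: 24 (2R,3S)-3,7-bis(benzyloxy)-2-{3-(benzyloxy)-4-[3,4,5-tris(benzyloxy)benzoyloxy]phenyl}chroman-5-yl 3,4,5-tris(benzyloxy)benzoate
Conditions: DCC, DMAP, CH2Cl2, rt
Reagents that add atoms: none
Why: Steglich esterification should acylate both free phenols (O5 and O4'), the only unprotected hydroxyls, so no selectivity is required.

Step 16
Reactants: 24 (2R,3S)-3,7-bis(benzyloxy)-2-{3-(benzyloxy)-4-[3,4,5-tris(benzyloxy)benzoyloxy]phenyl}chroman-5-yl 3,4,5-tris(benzyloxy)benzoate
Product: 25 catechin 5,4'-di-O-gallate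
Conditions: H2 (1 atm), Pd(OH)2/C, THF/MeOH, rt; filtration and evaporation without base
Reagents that add atoms: none
Why: Hydrogenolysis should remove all nine benzyl ethers while the aryl esters and the chroman C2–O bond survive, and the neutral medium is meant to suppress migration of the 4'-galloyl group to O3'.

**Compound list**
1 | 5-bromoresorcinol | Oc1cc(O)cc(Br)c1 | starting material
2 | [(2-bromo-4,6-dihydroxyphenyl)methylidene]dimethylammonium chloride | C[N+](C)=Cc1c(O)cc(O)cc1Br.[Cl-] | intermediate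
3 | 2-bromo-4,6-dihydroxybenzaldehyde | O=Cc1c(O)cc(O)cc1Br | intermediate
4 | 4-(benzyloxy)-2-bromo-6-hydroxybenzaldehyde | O=Cc1c(O)cc(OCc2ccccc2)cc1Br | intermediate
5 | 4-(benzyloxy)-2-bromo-6-(methoxymethoxy)benzaldehyde | O=Cc1c(OCOC)cc(OCc2ccccc2)cc1Br | intermediate
6 | [4-(benzyloxy)-2-bromo-6-(methoxymethoxy)phenyl]methanol | OCc1c(OCOC)cc(OCc2ccccc2)cc1Br | intermediate
7 | 5-(benzyloxy)-1-bromo-2-(bromomethyl)-3-(methoxymethoxy)benzene | BrCc1c(OCOC)cc(OCc2ccccc2)cc1Br | intermediate
8 | (R)-4-benzyloxazolidin-2-one | O=C1N[C@H](Cc2ccccc2)CO1 | starting material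
9 | benzyloxyacetyl chloride | O=C(Cl)COCc1ccccc1 | starting material
10 | lithium salt of (R)-4-benzyloxazolidin-2-one | O=C1N([Li])[C@H](Cc2ccccc2)CO1 | intermediate
11 | (4R)-4-benzyl-3-[2-(benzyloxy)acetyl]-1,3-oxazolidin-2-one | O=C(COCc1ccccc1)N1C(=O)OC[C@H]1Cc1ccccc1 | intermediate
12 | sodium (Z)-enolate of 11 | [Na]O/C(=C\OCc1ccccc1)N1C(=O)OC[C@H]1Cc1ccccc1 | intermediate
13 | (4R)-4-benzyl-3-[(2S)-2-(benzyloxy)-3-[4-(benzyloxy)-2-bromo-6-(methoxymethoxy)phenyl]propanoyl]-1,3-oxazolidin-2-one | O=C([C@@H](OCc1ccccc1)Cc1c(Br)cc(OCc2ccccc2)cc1OCOC)N1C(=O)OC[C@H]1Cc1ccccc1 | intermediate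
14 | (2S)-2-(benzyloxy)-3-[4-(benzyloxy)-2-bromo-6-(methoxymethoxy)phenyl]-N-methoxy-N-methylpropanamide | CON(C)C(=O)[C@@H](OCc1ccccc1)Cc1c(Br)cc(OCc2ccccc2)cc1OCOC | intermediate
15 | 2-(benzyloxy)phenol | Oc1ccccc1OCc1ccccc1 | starting material
16 | 2-(benzyloxy)-4-bromophenol | Oc1ccc(Br)cc1OCc1ccccc1 | intermediate
17 | 2-(benzyloxy)-4-bromo-1-(methoxymethoxy)benzene | COCOc1ccc(Br)cc1OCc1ccccc1 | intermediate
18 | [3-(benzyloxy)-4-(methoxymethoxy)phenyl]magnesium bromide | COCOc1ccc([Mg]Br)cc1OCc1ccccc1 | intermediate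
19 | (2S)-2-(benzyloxy)-3-[4-(benzyloxy)-2-bromo-6-(methoxymethoxy)phenyl]-1-[3-(benzyloxy)-4-(methoxymethoxy)phenyl]propan-1-one | O=C(c1ccc(OCOC)c(OCc2ccccc2)c1)[C@@H](OCc1ccccc1)Cc1c(Br)cc(OCc2ccccc2)cc1OCOC | intermediate
20 | (1R,2S)-2-(benzyloxy)-3-[4-(benzyloxy)-2-bromo-6-(methoxymethoxy)phenyl]-1-[3-(benzyloxy)-4-(methoxymethoxy)phenyl]propan-1-ol | O[C@H](c1ccc(OCOC)c(OCc2ccccc2)c1)[C@@H](OCc1ccccc1)Cc1c(Br)cc(OCc2ccccc2)cc1OCOC | intermediate
21 | (2R,3S)-3,7-bis(benzyloxy)-2-[3-(benzyloxy)-4-(methoxymethoxy)phenyl]-5-(methoxymethoxy)chroman | COCOc1ccc([C@H]2Oc3cc(OCc4ccccc4)cc(OCOC)c3C[C@@H]2OCc2ccccc2)cc1OCc1ccccc1 | intermediate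
22 | (2R,3S)-3,7-bis(benzyloxy)-2-[3-(benzyloxy)-4-hydroxyphenyl]chroman-5-ol | Oc1ccc([C@H]2Oc3cc(OCc4ccccc4)cc(O)c3C[C@@H]2OCc2ccccc2)cc1OCc1ccccc1 | intermediate
23 | 3,4,5-tris(benzyloxy)benzoic acid | OC(=O)c1cc(OCc2ccccc2)c(OCc2ccccc2)c(OCc2ccccc2)c1 | starting material
24 | (2R,3S)-3,7-bis(benzyloxy)-2-{3-(benzyloxy)-4-[3,4,5-tris(benzyloxy)benzoyloxy]phenyl}chroman-5-yl 3,4,5-tris(benzyloxy)benzoate | O=C(Oc1ccc([C@H]2Oc3cc(OCc4ccccc4)cc(OC(=O)c4cc(OCc5ccccc5)c(OCc5ccccc5)c(OCc5ccccc5)c4)c3C[C@@H]2OCc2ccccc2)cc1OCc1ccccc1)c1cc(OCc2ccccc2)c(OCc2ccccc2)c(OCc2ccccc2)c1 | intermediate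
25 | catechin 5,4'-di-O-gallate | O=C(Oc1ccc([C@H]2Oc3cc(O)cc(OC(=O)c4cc(O)c(O)c(O)c4)c3C[C@@H]2O)cc1O)c1cc(O)c(O)c(O)c1 | target

**Step count**
Total: 16 steps. Longest linear sequence: 13 steps (steps 1–5, 7, 8, 11–16).

**Steps most likely to fail**

Risk 1 (step 13, ring closure). Oxidative addition at the hindered bromide may be slow, so that β-hydride loss from the alkoxide (oxidation of the carbinol with loss of bromine) or intermolecular etherification takes over. The fallback forms the same ring from the other side, by Mitsunobu etherification with inversion at the benzylic carbon, and therefore needs the C1 epimer. It sets out from ketone 19. Reduction with (S)-Me-CBS oxazaborolidine and BH3·SMe2, with the aryl group acting as the large substituent, should give the (1S,2S)-alcohol F1. Miyaura borylation (B2pin2, PdCl2(dppf), KOAc, dioxane, 80 °C) should then give the aryl pinacol boronate F2. Oxidation with NaBO3·4H2O in THF/H2O should give the phenol F3. PPh3 and DIAD in THF at 0 °C should close ring C with inversion at the carbinol carbon, and the sequence comes back to the route at chroman 21.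

Risk 2 (step 7, glycolate alkylation). The electron-rich benzylic bromide may ionise and self-condense before it meets the thermally fragile glycolate enolate, and substitution at the doubly ortho-substituted benzylic carbon may be slow. The fallback avoids the halide and sets out from aldehyde 5. Horner–Wadsworth–Emmons olefination with methyl 2-(benzyloxy)-2-(dimethoxyphosphoryl)acetate (NaH, THF, 0 °C) should give the enol ether ester F4. Asymmetric hydrogenation with [Rh(cod)((S,S)-Et-DuPhos)]OTf and H2 in MeOH, using the ligand antipode that delivers the 2S centre, should give the saturated ester F5. MeNH(OMe)·HCl and i-PrMgCl in THF at −20 °C should convert the ester to the Weinreb amide, and the sequence comes back to the route at 14.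

Risk 3 (step 12, reduction). Competing coordination of zinc by the MOM ethers may weaken the chelate and give poor facial selectivity. The fallback sets C1 by inversion instead of by chelation and sets out from ketone 19. Catalyst-controlled CBS reduction as in the first fallback should give the (1S,2S)-alcohol F1. Mitsunobu esterification with 4-nitrobenzoic acid (PPh3, DIAD, THF, 0 °C) should invert C1 and give the (1R,2S)-4-nitrobenzoate F6. Methanolysis with K2CO3 in MeOH comes back to the route at alcohol 20.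

**Further compounds**
F1 | step 13 | (1S,2S)-2-(benzyloxy)-3-[4-(benzyloxy)-2-bromo-6-(methoxymethoxy)phenyl]-1-[3-(benzyloxy)-4-(methoxymethoxy)phenyl]propan-1-ol | O[C@@H](c1ccc(OCOC)c(OCc2ccccc2)c1)[C@@H](OCc1ccccc1)Cc1c(Br)cc(OCc2ccccc2)cc1OCOC
F2 | step 13 | (1S,2S)-2-(benzyloxy)-3-[4-(benzyloxy)-2-(methoxymethoxy)-6-(4,4,5,5-tetramethyl-1,3,2-dioxaborolan-2-yl)phenyl]-1-[3-(benzyloxy)-4-(methoxymethoxy)phenyl]propan-1-ol | O[C@@H](c1ccc(OCOC)c(OCc2ccccc2)c1)[C@@H](OCc1ccccc1)Cc1c(B2OC(C)(C)C(C)(C)O2)cc(OCc2ccccc2)cc1OCOC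
F3 | step 13 | 5-(benzyloxy)-2-[(2S,3S)-2-(benzyloxy)-3-[3-(benzyloxy)-4-(methoxymethoxy)phenyl]-3-hydroxypropyl]-3-(methoxymethoxy)phenol | O[C@@H](c1ccc(OCOC)c(OCc2ccccc2)c1)[C@@H](OCc1ccccc1)Cc1c(O)cc(OCc2ccccc2)cc1OCOC
F4 | step 7 | methyl (2Z)-2-(benzyloxy)-3-[4-(benzyloxy)-2-bromo-6-(methoxymethoxy)phenyl]prop-2-enoate | COC(=O)/C(OCc1ccccc1)=C/c1c(Br)cc(OCc2ccccc2)cc1OCOC
F5 | step 7 | methyl (2S)-2-(benzyloxy)-3-[4-(benzyloxy)-2-bromo-6-(methoxymethoxy)phenyl]propanoate | COC(=O)[C@@H](OCc1ccccc1)Cc1c(Br)cc(OCc2ccccc2)cc1OCOC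
F6 | step 12 | (1R,2S)-2-(benzyloxy)-3-[4-(benzyloxy)-2-bromo-6-(methoxymethoxy)phenyl]-1-[3-(benzyloxy)-4-(methoxymethoxy)phenyl]propyl 4-nitrobenzoate | O=C(O[C@H](c1ccc(OCOC)c(OCc2ccccc2)c1)[C@@H](OCc1ccccc1)Cc1c(Br)cc(OCc2ccccc2)cc1OCOC)c1ccc([N+](=O)[O-])cc1
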